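**Retrosynthetic overview** (azulene numbering: C1–C3 and C3a in the five-membered ring, C4–C8 in the seven-membered ring, C8a quaternary)
1. Target ⇐ C4–OH acylation of the C6-formyl 3,4-diol; the enal comes from a C6 tert-butyl ester, the C4 carbinol from a C4 ketone by hydroxyl-directed reduction.
2. The C3 carbinol comes from isopropyl addition to C3 of the bicyclic 3,4-dione, masked at C4 as its silyl enol ether; C3a is then set by equilibration next to the C4 ketone.
3. Seven-membered ring (formed second): intramolecular Claisen closure C3a–C4 of a keto diester, whose C6=C7 bond comes from a Horner–Wadsworth–Emmons reaction on the side-chain aldehyde.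
4. Five-membered ring (formed first): palladium-catalysed asymmetric trimethylenemethane [3+2] cycloaddition, which makes C1–C2 and C3a–C8a and sets the quaternary C8a.
5. Enabling feature: C3, the only oxygen-bearing carbon of the cyclopentane, lies between C2 and C3a, so C2–C3–C3a maps onto a trimethylenemethane unit whose exocyclic CH2 is a masked C3 carbonyl; C1 is a bare CH2 on quaternary C8a, so C8a=C1 maps onto a β,β-disubstituted nitroalkene whose nitro group (on C1) is later expelled.

Key step: step 3

Assumption: the silylated allyl acetate, the tert-butyl phosphonoacetate and the silyl-protected 4-hydroxybenzoic acid are taken as purchasable; the enantiomer of the phosphoramidite ligand is the one that gives the quaternary carbon as drawn.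

**Step 1**
Reactants: 1 2-methylallylmagnesium chloride; 2 triethyl orthoformate
Product: 3 4,4-diethoxy-2-methylbut-1-ene
Conditions: THF, 0 °C to reflux; aq. NH4Cl
Reagents that add atoms: none
Why: Bodroux–Chichibabin reaction, in which the allylic Grignard reagent replaces one ethoxide of the orthoformate and stops at the acetal; no stereocentre is formed.

**Step 2**
Reactants: 3 4,4-diethoxy-2-methylbut-1-ene
Product: 4 (E)-4,4-diethoxy-2-methyl-1-nitrobut-1-ene
Conditions: AgNO2 (3 equiv), TEMPO (0.4 equiv), 4 Å molecular sieves, ClCH2CH2Cl, 70 °C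
Reagents that add atoms: silver nitrite, [Ag+].[O-]N=O
Why: Radical nitration–dehydrogenation of a 1,1-disubstituted alkene (NO2 radical adds to the terminal carbon, TEMPO removes the hydrogen) should give the conjugated (E)-nitroalkene with nitro anti to the larger substituent, the acetal being inert.

**Step 3**
Reactants: 4 (E)-4,4-diethoxy-2-methyl-1-nitrobut-1-ene; 5 2-[(trimethylsilyl)methyl]prop-2-en-1-yl acetate
Product: 7 (1S,2R)-1-(2,2-diethoxyethyl)-1-methyl-4-methylidene-2-nitrocyclopentane, via trimethylenemethane–palladium zwitterion 6 (not isolated)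
Conditions: Pd(dba)2 (5 mol %), chiral BINOL-derived phosphoramidite with a 2,5-bis(2-naphthyl)pyrrolidine amine part (10 mol %), toluene, 25–45 °C
Reagents that add atoms: none
Why: Zerovalent palladium ionizes the allylic acetate of 5 and acetate removes the silyl group to give zwitterion 6, whose carbanionic CH2 adds to the β-carbon of 4 (the C3a–C8a bond, at the fully substituted carbon), after which the nitronate carbon attacks a terminus of the π-allylpalladium unit (the C1–C2 bond). The closest known reaction is the palladium-catalysed asymmetric trimethylenemethane [3+2] cycloaddition to nitroalkenes, here extended to a β,β-dialkyl acceptor. The cyclopentane closes in the second, intramolecular event as a five-membered exo-type allylic alkylation of the nitronate with palladium leaving. The quaternary stereocentre is set in the conjugate addition by the chiral ligand, which selects one face of the (E)-nitroalkene; the nitro-bearing carbon (expected nitro cis to methyl) need not be controlled because step 4 destroys it. The step needs chemoselectivity for cycloaddition over base-induced deconjugation of 4 and over protodesilylation of 6, which the neutral acetate-only medium and the high electrophilicity of the nitroalkene should secure; regioselectivity is no issue because the unsubstituted trimethylenemethane unit is symmetric.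

**Step 4**
Reactants: 7 (1S,2R)-1-(2,2-diethoxyethyl)-1-methyl-4-methylidene-2-nitrocyclopentane
Product: 9 (4R)-4-(2,2-diethoxyethyl)-4-methylcyclopent-2-en-1-one, via nitro ketone 8 (not isolated)
Conditions: O3, CH2Cl2, −78 °C; Me2S, −78 °C to rt; then DBU, 0 °C
Reagents that add atoms: ozone, O=[O+][O-]
Why: Ozonolysis cleaves the only C=C to the C3 ketone, and the resulting β-nitro ketone loses nitrous acid by E1cB elimination to the enone, which removes the activating group and the uncontrolled nitro stereocentre while the quaternary centre is untouched.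

**Step 5**
Reactants: 9 (4R)-4-(2,2-diethoxyethyl)-4-methylcyclopent-2-en-1-one
Product: 10 (3R)-3-(2,2-diethoxyethyl)-3-methylcyclopentan-1-one
Conditions: H2 (1 atm), Pd/C (10 wt % Pd), EtOAc, rt
Reagents that add atoms: none
Why: Heterogeneous hydrogenation of the disubstituted enone double bond; ketone and acetal survive and no new stereocentre arises.

**Step 6**
Reactants: 10 (3R)-3-(2,2-diethoxyethyl)-3-methylcyclopentan-1-one
Product: 11 2-[(1R)-1-methyl-3-oxocyclopentyl]acetaldehyde
Conditions: 1 M aq. HCl, THF, 0 °C to rt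
Reagents that add atoms: water, O
Why: Acid-catalysed acetal hydrolysis frees the aldehyde under conditions too mild for intramolecular aldolization; the quaternary centre cannot epimerize.

**Step 7**
Reactants: 12 tert-butyl 2-(diethoxyphosphoryl)acetate; 13 ethyl bromoacetate
Product: 14 1-tert-butyl 4-ethyl 2-(diethoxyphosphoryl)butanedioate
Conditions: NaH (1.0 equiv), THF, 0 °C; then 13, 0 °C to rt
Reagents that add atoms: none
Why: C-alkylation of the stabilized phosphonoacetate anion by a reactive α-bromo ester; the new stereocentre is racemic and is lost in step 8.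

**Step 8**
Reactants: 11 2-[(1R)-1-methyl-3-oxocyclopentyl]acetaldehyde; 14 1-tert-butyl 4-ethyl 2-(diethoxyphosphoryl)butanedioate
Product: 15 1-tert-butyl 4-ethyl (2E)-2-{2-[(1R)-1-methyl-3-oxocyclopentyl]ethylidene}butanedioate
Conditions: 14, NaH, THF, 0 °C; then 11, −20 °C to rt
Reagents that add atoms: none
Why: Horner–Wadsworth–Emmons olefination, selective for the aldehyde over the ketone, should give mainly the (E)-alkylidene succinate, which places the CH2CO2Et arm cis to the ring-bearing chain as the later ring closure requires.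

**Step 9**
Reactants: 15 1-tert-butyl 4-ethyl (2E)-2-{2-[(1R)-1-methyl-3-oxocyclopentyl]ethylidene}butanedioate
Product: 16 tert-butyl (8aR)-8a-methyl-3,4-dioxo-1,2,3,3a,4,5,8,8a-octahydroazulene-6-carboxylate
Conditions: KOtBu (2.2 equiv), THF, 0 °C to rt; then 1 M aq. HCl
Reagents that add atoms: none
Why: Intramolecular Claisen (Dieckmann-type) condensation, in which only the ketone enolate next to the quaternary carbon can reach the ethyl ester held cis on the (E)-alkene (the tert-butyl ester is trans and hindered) and deprotonation of the 1,3-diketone makes the seven-membered closure irreversible; C3a becomes an enolized centre that is set in step 11.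

**Step 10**
Reactants: 16 tert-butyl (8aR)-8a-methyl-3,4-dioxo-1,2,3,3a,4,5,8,8a-octahydroazulene-6-carboxylate
Product: 17 tert-butyl (8aR)-4-[(tert-butyldimethylsilyl)oxy]-8a-methyl-3-oxo-1,2,3,5,8,8a-hexahydroazulene-6-carboxylate
Conditions: TBSOTf (1.1 equiv), Et3N, CH2Cl2, −78 °C
Reagents that add atoms: tert-butyldimethylsilyl trifluoromethanesulfonate, CC(C)(C)[Si](C)(C)OS(=O)(=O)C(F)(F)F
Why: O-Silylation of the enolized 1,3-diketone should place silicon on the C4 oxygen, because the enol double bond exocyclic to the five-membered ring is the favoured tautomer, which leaves C3 as the only free carbonyl.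

**Step 11**
Reactants: 17 tert-butyl (8aR)-4-[(tert-butyldimethylsilyl)oxy]-8a-methyl-3-oxo-1,2,3,5,8,8a-hexahydroazulene-6-carboxylate
Product: 19 tert-butyl (3R,3aR,8aR)-3-hydroxy-8a-methyl-4-oxo-3-(propan-2-yl)-1,2,3,3a,4,5,8,8a-octahydroazulene-6-carboxylate, via silyl enol ether carbinol 18 (not isolated)
Conditions: iPrMgCl, anhydrous CeCl3, THF, −78 to −40 °C; aq. NH4Cl; then Bu4NF, AcOH, THF, 0 °C to rt
Reagents that add atoms: isopropylmagnesium chloride, CC(C)[Mg]Cl
Why: Organocerium 1,2-addition to the C3 carbonyl of the vinylogous silyl ester from the face anti to the pseudo-axial angular methyl sets C3, and buffered fluoride then frees the C4 ketone while C3a is protonated and equilibrates to the trans-fused epimer, in which the C4 carbonyl carbon is anti to isopropyl and hydrogen-bonded to the cis hydroxyl.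

**Step 12**
Reactants: 19 tert-butyl (3R,3aR,8aR)-3-hydroxy-8a-methyl-4-oxo-3-(propan-2-yl)-1,2,3,3a,4,5,8,8a-octahydroazulene-6-carboxylate
Product: 20 tert-butyl (3R,3aS,4S,8aR)-3,4-dihydroxy-8a-methyl-3-(propan-2-yl)-1,2,3,3a,4,5,8,8a-octahydroazulene-6-carboxylate
Conditions: Me4NBH(OAc)3, AcOH/MeCN, −20 °C
Reagents that add atoms: none
Why: Evans–Saksena reduction, in which the C3 hydroxyl binds boron and delivers hydride intramolecularly to the C4 ketone, should give the 1,3-anti diol, which is the (4S) carbinol; the enoate is inert to this hydride.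

**Step 13**
Reactants: 20 tert-butyl (3R,3aS,4S,8aR)-3,4-dihydroxy-8a-methyl-3-(propan-2-yl)-1,2,3,3a,4,5,8,8a-octahydroazulene-6-carboxylate
Product: 21 (3R,3aS,4S,8aR)-6-(hydroxymethyl)-8a-methyl-3-(propan-2-yl)-1,2,3,3a,4,5,8,8a-octahydroazulene-3,4-diol
Conditions: iBu2AlH (excess), CH2Cl2, −78 to 0 °C; aq. potassium sodium tartrate
Reagents that add atoms: none
Why: 1,2-Reduction of the α,β-unsaturated tert-butyl ester to the allylic alcohol; the alkene and the carbinol centres are unaffected.

**Step 14**
Reactants: 21 (3R,3aS,4S,8aR)-6-(hydroxymethyl)-8a-methyl-3-(propan-2-yl)-1,2,3,3a,4,5,8,8a-octahydroazulene-3,4-diol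
Product: 22 (3R,3aS,4S,8aR)-3,4-dihydroxy-8a-methyl-3-(propan-2-yl)-1,2,3,3a,4,5,8,8a-octahydroazulene-6-carbaldehyde
Conditions: MnO2 (activated, excess), CH2Cl2, rt
Reagents that add atoms: none
Why: Allylic oxidation with MnO2 touches only the primary allylic alcohol and gives the conjugated enal without moving the double bond.

**Step 15**
Reactants: 22 (3R,3aS,4S,8aR)-3,4-dihydroxy-8a-methyl-3-(propan-2-yl)-1,2,3,3a,4,5,8,8a-octahydroazulene-6-carbaldehyde; 23 4-[(tert-butyldimethylsilyl)oxy]benzoic acid
Product: 24 (3R,3aS,4S,8aR)-6-formyl-3-hydroxy-8a-methyl-3-(propan-2-yl)-1,2,3,3a,4,5,8,8a-octahydroazulen-4-yl 4-[(tert-butyldimethylsilyl)oxy]benzoate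
Conditions: EDC·HCl, DMAP, CH2Cl2, rt
Reagents that add atoms: none
Why: Steglich-type esterification acylates the secondary C4 hydroxyl with retention, the tertiary C3 hydroxyl being unreactive.

**Step 16**
Reactants: 24 (3R,3aS,4S,8aR)-6-formyl-3-hydroxy-8a-methyl-3-(propan-2-yl)-1,2,3,3a,4,5,8,8a-octahydroazulen-4-yl 4-[(tert-butyldimethylsilyl)oxy]benzoate
Product: 25 (3R,3aS,4S,8aR)-6-formyl-3-hydroxy-8a-methyl-3-(propan-2-yl)-1,2,3,3a,4,5,8,8a-octahydroazulen-4-yl 4-hydroxybenzoate
Conditions: Bu4NF, AcOH, THF, 0 °C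
Reagents that add atoms: none
Why: Fluoride cleaves the aryl silyl ether much faster than it attacks the hindered benzoate or the enal, and acetic acid buffers the phenoxide so that no acyl migration or retro-aldol reaction should occur.

**Compound list**
1 | 2-methylallylmagnesium chloride | CC(=C)C[Mg]Cl | starting material
2 | triethyl orthoformate | CCOC(OCC)OCC | starting material
3 | 4,4-diethoxy-2-methylbut-1-ene | C=C(C)CC(OCC)OCC | intermediate
4 | (E)-4,4-diethoxy-2-methyl-1-nitrobut-1-ene | CCOC(C/C(C)=C/[N+](=O)[O-])OCC | intermediate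
5 | 2-[(trimethylsilyl)methyl]prop-2-en-1-yl acetate | CC(=O)OCC(=C)C[Si](C)(C)C | starting material
6 | trimethylenemethane–palladium zwitterion (phosphoramidite ligand not drawn) | [CH2-]C(=C)C[Pd+] | intermediate
7 | (1S,2R)-1-(2,2-diethoxyethyl)-1-methyl-4-methylidene-2-nitrocyclopentane | C=C1C[C@@H]([N+](=O)[O-])[C@](C)(CC(OCC)OCC)C1 | intermediate
8 | (3R,4R)-3-(2,2-diethoxyethyl)-3-methyl-4-nitrocyclopentan-1-one | O=C1C[C@@H]([N+](=O)[O-])[C@](C)(CC(OCC)OCC)C1 | intermediate
9 | (4R)-4-(2,2-diethoxyethyl)-4-methylcyclopent-2-en-1-one | O=C1C=C[C@](C)(CC(OCC)OCC)C1 | intermediate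
10 | (3R)-3-(2,2-diethoxyethyl)-3-methylcyclopentan-1-one | O=C1CC[C@](C)(CC(OCC)OCC)C1 | intermediate
11 | 2-[(1R)-1-methyl-3-oxocyclopentyl]acetaldehyde | O=C1CC[C@](C)(CC=O)C1 | intermediate
12 | tert-butyl 2-(diethoxyphosphoryl)acetate | CCOP(=O)(CC(=O)OC(C)(C)C)OCC | starting material
13 | ethyl bromoacetate | BrCC(=O)OCC | starting material
14 | 1-tert-butyl 4-ethyl 2-(diethoxyphosphoryl)butanedioate (racemic) | CCOC(=O)CC(C(=O)OC(C)(C)C)P(=O)(OCC)OCC | intermediate
15 | 1-tert-butyl 4-ethyl (2E)-2-{2-[(1R)-1-methyl-3-oxocyclopentyl]ethylidene}butanedioate | O=C1CC[C@](C)(C/C=C(\CC(=O)OCC)C(=O)OC(C)(C)C)C1 | intermediate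
16 | tert-butyl (8aR)-8a-methyl-3,4-dioxo-1,2,3,3a,4,5,8,8a-octahydroazulene-6-carboxylate (enolized 1,3-diketone, C3a not fixed) | O=C1CC[C@]2(C)CC=C(C(=O)OC(C)(C)C)CC(=O)C12 | intermediate
17 | tert-butyl (8aR)-4-[(tert-butyldimethylsilyl)oxy]-8a-methyl-3-oxo-1,2,3,5,8,8a-hexahydroazulene-6-carboxylate | O=C1CC[C@]2(C)CC=C(C(=O)OC(C)(C)C)CC(O[Si](C)(C)C(C)(C)C)=C12 | intermediate
18 | tert-butyl (3R,8aR)-4-[(tert-butyldimethylsilyl)oxy]-3-hydroxy-8a-methyl-3-(propan-2-yl)-1,2,3,5,8,8a-hexahydroazulene-6-carboxylate | CC(C)[C@]1(O)CC[C@]2(C)CC=C(C(=O)OC(C)(C)C)CC(O[Si](C)(C)C(C)(C)C)=C12 | intermediate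
19 | tert-butyl (3R,3aR,8aR)-3-hydroxy-8a-methyl-4-oxo-3-(propan-2-yl)-1,2,3,3a,4,5,8,8a-octahydroazulene-6-carboxylate | CC(C)[C@]1(O)CC[C@]2(C)CC=C(C(=O)OC(C)(C)C)CC(=O)[C@H]21 | intermediate
20 | tert-butyl (3R,3aS,4S,8aR)-3,4-dihydroxy-8a-methyl-3-(propan-2-yl)-1,2,3,3a,4,5,8,8a-octahydroazulene-6-carboxylate | CC(C)[C@]1(O)CC[C@]2(C)CC=C(C(=O)OC(C)(C)C)C[C@H](O)[C@H]21 | intermediate
21 | (3R,3aS,4S,8aR)-6-(hydroxymethyl)-8a-methyl-3-(propan-2-yl)-1,2,3,3a,4,5,8,8a-octahydroazulene-3,4-diol | CC(C)[C@]1(O)CC[C@]2(C)CC=C(CO)C[C@H](O)[C@H]21 | intermediate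
22 | (3R,3aS,4S,8aR)-3,4-dihydroxy-8a-methyl-3-(propan-2-yl)-1,2,3,3a,4,5,8,8a-octahydroazulene-6-carbaldehyde | CC(C)[C@]1(O)CC[C@]2(C)CC=C(C=O)C[C@H](O)[C@H]21 | intermediate
23 | 4-[(tert-butyldimethylsilyl)oxy]benzoic acid | CC(C)(C)[Si](C)(C)Oc1ccc(cc1)C(=O)O | starting material
24 | (3R,3aS,4S,8aR)-6-formyl-3-hydroxy-8a-methyl-3-(propan-2-yl)-1,2,3,3a,4,5,8,8a-octahydroazulen-4-yl 4-[(tert-butyldimethylsilyl)oxy]benzoate | CC(C)[C@]1(O)CC[C@]2(C)CC=C(C=O)C[C@H](OC(=O)c3ccc(O[Si](C)(C)C(C)(C)C)cc3)[C@H]21 | intermediate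
25 | (3R,3aS,4S,8aR)-6-formyl-3-hydroxy-8a-methyl-3-(propan-2-yl)-1,2,3,3a,4,5,8,8a-octahydroazulen-4-yl 4-hydroxybenzoate | CC(C)[C@]1(O)CC[C@]2(C)CC=C(C=O)C[C@H](OC(=O)c3ccc(O)cc3)[C@H]21 | target

**Step count:** 16 steps in total; longest linear sequence 15 steps (steps 1–6 and 8–16; step 7 is a side branch).

**Steps most likely to fail**

Step 3. The β,β-dialkyl nitroalkene may add the zwitterion too slowly, so that base-induced deconjugation of 4 to its allylic nitro isomer or protodesilylation of 6 takes over, and the ligand may discriminate the two faces of the fully substituted carbon incompletely. The fallback sets out from 4 and comes back at 9, and makes the two ring bonds in separate operations. Amine–thiourea-catalysed enamine Michael addition of acetone to 4 should give (R)-6,6-diethoxy-4-methyl-4-(nitromethyl)hexan-2-one F1. An oxidative Nef reaction (NaOMe, MeOH, then KMnO4 and MgSO4 at 0 °C) converts the nitromethyl group into the aldehyde (R)-2-(2,2-diethoxyethyl)-2-methyl-4-oxopentanal F2. Intramolecular aldol condensation of the methyl ketone onto the aldehyde (KOH, MeOH) then closes the cyclopentenone and gives 9.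

Step 9. The other ring enolate may add in a conjugate sense to the alkylidene succinate, the side-chain double bond may migrate toward the ethyl ester before closure, and the seven-membered Claisen closure may be slow. The fallback sets out from 9 and comes back at 16, and runs the closure on the cross-conjugated dienolate of the enone, where C5 is the only enolizable ring carbon. Aqueous HCl in THF unmasks 2-[(1R)-1-methyl-4-oxocyclopent-2-en-1-yl]acetaldehyde F3. Horner–Wadsworth–Emmons reaction with 14 (NaH, THF) gives 1-tert-butyl 4-ethyl (2E)-2-{2-[(1R)-1-methyl-4-oxocyclopent-2-en-1-yl]ethylidene}butanedioate F4. LiN(SiMe3)2 (THF, −78 to 0 °C) should effect the ring closure to tert-butyl (8aS)-8a-methyl-3,4-dioxo-3,3a,4,5,8,8a-hexahydroazulene-6-carboxylate F5. Selective hydrogenation of the disubstituted enone double bond (H2, Pd/C, EtOAc, monitored) returns 16.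

Step 11. The silyl group may migrate to the C3 oxygen so that the reagent meets a free C4 carbonyl, the isopropyl reagent may reduce (β-hydride transfer) or enolize instead of adding, and the facial bias of the angular methyl may be too small. The fallback sets out from 17 and comes back at 19, and introduces the isopropyl group in two stages. 2-Propenylmagnesium bromide with CeCl3 (an sp2 nucleophile that cannot transfer a β-hydride) adds to C3 to give tert-butyl (3R,8aR)-4-[(tert-butyldimethylsilyl)oxy]-3-hydroxy-8a-methyl-3-(prop-1-en-2-yl)-1,2,3,5,8,8a-hexahydroazulene-6-carboxylate F6. Bu4NF with AcOH frees the C4 ketone to give tert-butyl (3S,3aR,8aR)-3-hydroxy-8a-methyl-4-oxo-3-(prop-1-en-2-yl)-1,2,3,3a,4,5,8,8a-octahydroazulene-6-carboxylate F7. Homogeneous hydrogenation with RhCl(PPh3)3 should reduce the 1,1-disubstituted alkene in preference to the trisubstituted enoate and give 19.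

**Further compounds**
F1 | step 3 | (R)-6,6-diethoxy-4-methyl-4-(nitromethyl)hexan-2-one | CC(=O)C[C@@](C)(CC(OCC)OCC)C[N+](=O)[O-]
F2 | step 3 | (R)-2-(2,2-diethoxyethyl)-2-methyl-4-oxopentanal | CC(=O)C[C@@](C)(CC(OCC)OCC)C=O
F3 | step 9 | 2-[(1R)-1-methyl-4-oxocyclopent-2-en-1-yl]acetaldehyde | O=C1C=C[C@](C)(CC=O)C1
F4 | step 9 | 1-tert-butyl 4-ethyl (2E)-2-{2-[(1R)-1-methyl-4-oxocyclopent-2-en-1-yl]ethylidene}butanedioate | O=C1C=C[C@](C)(C/C=C(\CC(=O)OCC)C(=O)OC(C)(C)C)C1
F5 | step 9 | tert-butyl (8aS)-8a-methyl-3,4-dioxo-3,3a,4,5,8,8a-hexahydroazulene-6-carboxylate | O=C1C=C[C@]2(C)CC=C(C(=O)OC(C)(C)C)CC(=O)C12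
F6 | step 11 | tert-butyl (3R,8aR)-4-[(tert-butyldimethylsilyl)oxy]-3-hydroxy-8a-methyl-3-(prop-1-en-2-yl)-1,2,3,5,8,8a-hexahydroazulene-6-carboxylate | CC(=C)[C@]1(O)CC[C@]2(C)CC=C(C(=O)OC(C)(C)C)CC(O[Si](C)(C)C(C)(C)C)=C12
F7 | step 11 | tert-butyl (3S,3aR,8aR)-3-hydroxy-8a-methyl-4-oxo-3-(prop-1-en-2-yl)-1,2,3,3a,4,5,8,8a-octahydroazulene-6-carboxylate | CC(=C)[C@]1(O)CC[C@]2(C)CC=C(C(=O)OC(C)(C)C)CC(=O)[C@H]21
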